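The route rests on disconnecting C10–C11, which opens the six-membered ring of the bicyclo[3.1.1]heptane fused across cyclobutane C1–C2–C8–C7 of the tricyclo[5.4.0.0^2,8]undecane core. C11 is a carbonyl carbon on C1 and C9 carries a methyl group, so a carbonyl-ene reaction between a C1 aldehyde and a C8 isopropenyl group, held cis-1,3 on the cyclobutane, forms C10–C11, closes that ring and leaves a C11 carbinol and a C9 methylene in one operation. The precursor, aldehyde 28, is a bicyclo[4.1.1]octane made by Wolff contraction of a bicyclo[4.2.1]nonanone, whose bridged frame first sets C3, C5 and C6.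

Key step: step 22

Remark: locants are those of the target skeleton throughout; in the cyclopentanone intermediates the ring carbonyl carbon is the future C9 and its α-methylene the future C8, the hydroxymethyl carbon on C1 is the future C11, and the C6 epimers formed in step 6 are carried together because C6 becomes planar again in step 9.

Step 1
Reactants: 1 2-methylcyclopent-2-en-1-one
Product: 3 (2S,3R)-2-allyl-3-{[dimethyl(propan-2-yloxy)silyl]methyl}-2-methylcyclopentan-1-one, via magnesium enolate 2 (not isolated)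
Conditions: Cu(OTf)2 (4 mol %), chiral hydroxyalkyl-imidazolinium chloride (NHC precursor, 5 mol %), (i-PrO)Me2SiCH2MgCl, Et2O, −30 °C; then allyl iodide, DMPU, −30 °C → rt
Reagents that add atoms: (isopropoxydimethylsilyl)methylmagnesium chloride CC(C)O[Si](C)(C)C[Mg]Cl; allyl iodide C=CCI
Why: Copper/NHC-catalysed asymmetric conjugate addition of a Grignard reagent to an α-methyl cyclic enone sets C1 under ligand control, and allylation of the magnesium enolate anti to the new C1 substituent sets quaternary C2 (conjugate addition–enolate trapping).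

Step 2
Reactants: 3 silylmethyl ketone
Product: 4 (2S,3R)-2-allyl-3-(hydroxymethyl)-2-methylcyclopentan-1-one
Conditions: KF, KHCO3, 30% H2O2, THF/MeOH, rt
Reagents that add atoms: hydrogen peroxide OO
Why: Tamao oxidation turns the alkoxysilyl C–Si bond into the primary C11–OH without touching C1 or C2.

Step 3
Reactants: 4 hydroxy ketone
Product: 5 (2S,3R)-2-allyl-2-methyl-3-[(triethylsilyloxy)methyl]cyclopentan-1-one
Conditions: Et3SiCl, imidazole, CH2Cl2, 0 °C
Reagents that add atoms: chlorotriethylsilane CC[Si](Cl)(CC)CC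
Why: Silylation of the primary alcohol gives an ether that survives the base and organometallic steps and is removed later by mild acid.

Step 4
Reactants: 5 allyl ketone
Product: 6 (2S,3R)-2-methyl-2-[(E)-prop-1-enyl]-3-[(triethylsilyloxy)methyl]cyclopentan-1-one
Conditions: RuHCl(CO)(PPh3)3 (5 mol %), toluene, 80 °C
Reagents that add atoms: none
Why: Ruthenium hydride-catalysed alkene isomerisation (hydrometalation/β-hydride elimination) moves the double bond next to quaternary C2, so that C3 becomes vinylic for the later ring-closing metathesis.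

Step 5
Reactants: 6 propenyl ketone
Product: 7 (4R,5S)-5-methyl-5-[(E)-prop-1-enyl]-4-[(triethylsilyloxy)methyl]cyclopent-2-en-1-one
Conditions: LiN(i-Pr)2, THF, −78 °C; then PhS(Cl)=N-t-Bu, −78 °C
Reagents that add atoms: none
Why: C8 is the only enolisable position, and sulfinylation of its lithium enolate with the sulfinimidoyl chloride followed by syn-elimination gives the C7=C8 enone in one pot (enolate dehydrogenation).

Step 6
Reactants: 7 enone; 8 tert-butyl[(1-methoxyprop-1-en-1-yl)oxy]dimethylsilane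
Product: 9 methyl 2-{3-(tert-butyldimethylsilyloxy)-4-methyl-4-[(E)-prop-1-enyl]-5-[(triethylsilyloxy)methyl]cyclopent-2-en-1-yl}propanoate (C6 epimers)
Conditions: t-BuMe2SiOTf (10 mol %), CH2Cl2, −78 °C
Reagents that add atoms: none
Why: Mukaiyama–Michael addition with silyl transfer; the ketene acetal attacks C7 anti to the neighbouring C1 substituent, which sets C7 trans to C1, and the product emerges as the C9 silyl enol ether, which masks the cyclopentanone.

Step 7
Reactants: 9 ester
Product: 11 4-{3-(tert-butyldimethylsilyloxy)-4-methyl-4-[(E)-prop-1-enyl]-5-[(triethylsilyloxy)methyl]cyclopent-2-en-1-yl}pent-1-en-3-one (C6 epimers), via Weinreb amide 10 (not isolated)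
Conditions: MeNH(OMe)·HCl, i-PrMgCl, THF, −20 °C; then CH2=CHMgBr, −20 → 0 °C; cold aq. NH4Cl
Reagents that add atoms: vinylmagnesium bromide C=C[Mg]Br; N,O-dimethylhydroxylamine hydrochloride CNOC.Cl (atoms in 10 only)
Why: Weinreb ketone synthesis run in one flask: the ester is converted into the N-methoxy-N-methylamide, whose chelated tetrahedral adduct with the vinyl Grignard reagent stops at the ketone stage.

Step 8
Reactants: 11 vinyl ketone
Product: 12 bicyclo[4.2.1]nonadienone (C5 ketone, C3=C4 alkene, C8=C9 silyl enol ether, C6 epimers)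
Conditions: (H2IMes)(PCy3)Cl2Ru=CHPh (second-generation Grubbs catalyst, 10 mol %), CH2Cl2 (0.002 M), 40 °C
Reagents that add atoms: none
Why: Ring-closing metathesis of the C2 propenyl group with the vinyl ketone, which sit cis-1,3 on the cyclopentene, closes the seven-membered enone ring with loss of propene.

Step 9
Reactants: 12 bicyclic enone
Product: 13 C6-quaternary enone with C6–CH2OH syn to C1 and C6–CH3 anti to C1
Conditions: LiN(i-Pr)2, THF, −78 °C; CH2O (gas), −78 °C; AcOH
Reagents that add atoms: formaldehyde C=O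
Why: α′-Deprotonation of the enone is possible only at C6, and the aldol addition to formaldehyde should occur on the ring face syn to the one-carbon bridge C1 (only its hydrogen points at the ring) and anti to the C8=C9 bridge, which sets quaternary C6.

Step 10
Reactants: 13 hydroxymethyl enone
Product: 14 C6–CH2OSiMe2t-Bu enone
Conditions: t-BuMe2SiCl, imidazole, DMF, rt
Reagents that add atoms: tert-butylchlorodimethylsilane CC(C)(C)[Si](C)(C)Cl
Why: Silylation of the primary alcohol blocks retro-aldol loss of formaldehyde and installs the ether kept until step 29.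

Step 11
Reactants: 14 enone
Product: 16 β-hydroxy ketone (C3–OH syn to C1, C5 ketone), via C3 pinacol boronate 15 (not isolated)
Conditions: CuCl (10 mol %), Xantphos (10 mol %), NaOt-Bu (15 mol %), B2pin2, MeOH, THF, rt; then NaBO3·4H2O, THF/H2O
Reagents that add atoms: sodium perborate [Na+].[Na+].O[B-]1(O)OO[B-](O)(O)OO1; bis(pinacolato)diboron CC1(C)OB(OC1(C)C)B2OC(C)(C)C(C)(C)O2 (atoms in 15 only)
Why: Copper-catalysed conjugate borylation should deliver boron to C3 from the same open face syn to C1, and the stereoretentive perborate oxidation then gives the C3 carbinol.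

Step 12
Reactants: 16 β-hydroxy ketone
Product: 17 C3 tert-butyldimethylsilyl ether, C5 ketone
Conditions: t-BuMe2SiOTf (1.1 equiv), 2,6-lutidine, CH2Cl2, −78 °C
Reagents that add atoms: tert-butyldimethylsilyl triflate CC(C)(C)[Si](C)(C)OS(=O)(=O)C(F)(F)F
Why: Silyl triflate etherification of the hindered secondary alcohol at low temperature, before any second hydroxyl exists, so the two ring oxygens stay differentiated.

Step 13
Reactants: 17 C5 ketone
Product: 18 C5 alcohol (OH anti to C1 and anti to the C3 silyloxy group)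
Conditions: (S)-2-methyl-CBS-oxazaborolidine (0.5 equiv), catecholborane, toluene, −78 → −40 °C
Reagents that add atoms: none
Why: Corey–Bakshi–Shibata reduction; with quaternary C6 as the large and C4H2 as the small flank, the (S)-catalyst delivers hydride to the carbonyl face syn to C1, so the C5 hydroxyl ends up on the opposite face.

Step 14
Reactants: 18 C5 alcohol
Product: 19 C5 4-methoxybenzyl ether
Conditions: NaH, 4-MeOC6H4CH2Cl, n-Bu4NI (cat.), THF/DMF, 0 °C → rt
Reagents that add atoms: 4-methoxybenzyl chloride COc1ccc(CCl)cc1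
Why: Williamson etherification; no carbonyl group is present at this stage, so the hindered alkoxide is alkylated without enolate side reactions.

Step 15
Reactants: 19 silyl enol ether
Product: 20 bicyclo[4.2.1]nonanone with C9 ketone and free C11 hydroxymethyl on C1
Conditions: PPTS, MeOH/CH2Cl2, rt
Reagents that add atoms: none
Why: Mild acid methanolysis cleaves the silyl enol ether by protonation at C8 and removes the primary triethylsilyl ether, while the two tert-butyldimethylsilyl ethers and the 4-methoxybenzyl ether are stable.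

Step 16
Reactants: 20 keto alcohol
Product: 22 C8 diazo C9 ketone, via trifluoroacetyl ketone 21 (not isolated)
Conditions: LiN(SiMe3)2 (3.2 equiv), THF, −78 °C; CF3CO2CH2CF3; then MeSO2N3, Et3N, H2O, MeCN, rt
Reagents that add atoms: methanesulfonyl azide CS(=O)(=O)N=[N+]=[N-]; 2,2,2-trifluoroethyl trifluoroacetate FC(F)(F)COC(=O)C(F)(F)F (atoms in 21 only)
Why: Deacylative diazo transfer to the single α-methylene C8 after its trifluoroacetylation; the O-trifluoroacetate formed on the primary alcohol is hydrolysed in the aqueous amine medium.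

Step 17
Reactants: 22 diazo ketone
Product: 24 bicyclo[4.1.1]octane C8 methyl ester (C8 epimers), via ketene 23 (not isolated)
Conditions: hν (365 nm), MeOH, rt
Reagents that add atoms: methanol CO
Why: Photochemical Wolff rearrangement; C2 migrates with retention from C9 to C8, contracting the cyclopentanone to the cyclobutane, and methanol traps the ketene as the ester.

Step 18
Reactants: 24 hydroxy ester
Product: 25 lactone bridging C8 and C1 (C8–C9(=O)–O–C11H2–C1)
Conditions: KOt-Bu (0.3 equiv), toluene, 80 °C, 4 Å MS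
Reagents that add atoms: none
Why: Base-mediated ester epimerisation with lactonisation; only the epimer with the ester cis-1,3 to the C1 hydroxymethyl group can close the bridged δ-lactone, so both C8 epimers are funnelled to one lactone and C8 is set.

Step 19
Reactants: 25 lactone
Product: 26 cyclic methyl hemiketal (masked C8 acetyl / C11 alcohol)
Conditions: MeLi (1.1 equiv), THF, −78 °C; aq. NH4Cl
Reagents that add atoms: methyllithium [Li]C
Why: Single addition of methyllithium to the lactone stops at the lithium hemiketal alkoxide at −78 °C, which gives the methyl ketone as its hemiketal.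

Step 20
Reactants: 26 hemiketal
Product: 27 C8 isopropenyl C11 primary alcohol
Conditions: Ph3PCH3Br, KOt-Bu (4 equiv), THF, 0 → 40 °C
Reagents that add atoms: methyltriphenylphosphonium bromide C[P+](c1ccccc1)(c1ccccc1)c1ccccc1.[Br-]
Why: Wittig methylenation of the ring-opened hydroxy methyl ketone installs the isopropenyl group without passing through a cyclobutylcarbinyl cation, which would ring-expand.

Step 21
Reactants: 27 alcohol
Product: 28 C1 aldehyde with C8 isopropenyl (key-step precursor)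
Conditions: Dess–Martin periodinane, NaHCO3, CH2Cl2, 0 °C → rt
Reagents that add atoms: none
Why: Dess–Martin oxidation of the primary alcohol under buffered conditions that do not epimerise C1.

Step 22
Reactants: 28 aldehyde
Product: 29 tricyclic C11 alcohol (OH syn to C7) with C9 exocyclic methylene
Conditions: Me2AlCl (2.5 equiv), CH2Cl2, −78 → −40 °C; aq. potassium sodium tartrate
Reagents that add atoms: none
Why: Me2AlCl binds the aldehyde oxygen, the terminal CH2 of the isopropenyl group (future C10) attacks the carbonyl carbon C11, and a hydrogen of the allylic methyl group passes to oxygen through a six-membered ene transition state, leaving the methylene on C9. The closest known reaction type is the Lewis-acid-promoted intramolecular carbonyl-ene cyclisation of aldehydes onto 1,1-disubstituted alkenes tethered through the central alkene carbon, which gives 3-methylenecyclohexanols. The six-membered ring C1–C11–C10–C9–C8–C7 closes in a 6-exo-trig sense at the carbonyl group with alkene carbons C9 and C10 both inside the new ring, completing the bicyclo[3.1.1]heptane. The new stereocentre C11 is controlled by the aluminium-bound oxygen pointing to the C7–H side, away from the C2 methyl group that overhangs the forming ring. The step needs ene closure in preference to chloride capture, alkene migration or epimerisation at C1; the bicyclo[4.1.1]octane frame holds the two arms cis-1,3 within bonding distance, and Me2AlCl acts as both a mild Lewis acid and a proton scavenger.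

Step 23
Reactants: 29 homoallylic alcohol
Product: 30 C11 ketone with C9 exocyclic methylene
Conditions: Dess–Martin periodinane, NaHCO3, CH2Cl2, 0 °C
Reagents that add atoms: none
Why: Buffered Dess–Martin oxidation gives the β,γ-unsaturated ketone without moving the double bond into conjugation.

Step 24
Reactants: 30 ketone
Product: 31 C11 alcohol (OH syn to C2) with C9 exocyclic methylene
Conditions: LiBH(s-Bu)3, THF, −78 °C; then NaOH, H2O2
Reagents that add atoms: none
Why: Bulky hydride reduction; the reagent attacks the C11 carbonyl from the C7–H side, away from the C2 methyl group over the six-membered ring, which places the hydroxyl syn to C2.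

Step 25
Reactants: 31 homoallylic alcohol
Product: 32 C9 methyl (syn to C7) C11 alcohol
Conditions: [Ir(cod)(PCy3)(py)]PF6 (10 mol %), H2 (1 atm), CH2Cl2, rt
Reagents that add atoms: none
Why: Hydroxyl-directed hydrogenation; iridium bound to the C11 hydroxyl delivers hydrogen to the exocyclic alkene on the same face, so hydrogen enters C9 syn to C2 and the methyl group ends up syn to C7.

Step 26
Reactants: 32 alcohol
Product: 33 C11 ketone
Conditions: Dess–Martin periodinane, NaHCO3, CH2Cl2, rt
Reagents that add atoms: none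
Why: Dess–Martin oxidation of the secondary alcohol; C1 is a bridgehead of the bicyclo[3.1.1]heptane and C9 is β to the ketone, so neither can epimerise.

Step 27
Reactants: 33 4-methoxybenzyl ether
Product: 34 C5 alcohol
Conditions: DDQ, CH2Cl2/pH 7 buffer, 0 °C → rt
Reagents that add atoms: none
Why: Oxidative cleavage of the 4-methoxybenzyl ether by hydride abstraction and hydrolysis frees only the C5 hydroxyl, the two silyl ethers being inert.

Step 28
Reactants: 34 C5 alcohol; 35 angelic acid
Product: 37 C5 angelate bis-silyl ether, via mixed anhydride 36 (not isolated)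
Conditions: 35, 2,4,6-Cl3C6H2COCl, Et3N, toluene, rt; then 34, toluene, 80 °C
Reagents that add atoms: 2,4,6-trichlorobenzoyl chloride O=C(Cl)c1c(Cl)cc(Cl)cc1Cl (atoms in 36 only)
Why: Yamaguchi esterification through the mixed trichlorobenzoic anhydride acylates the hindered secondary alcohol without a nucleophilic catalyst, which avoids isomerisation of the (Z)-2-methylbut-2-enoate to the tiglate.

Step 29
Reactants: 37 bis-silyl ether
Product: 38 diol (C3–OH and primary OH)
Conditions: HF·pyridine, pyridine, THF, 0 °C → rt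
Reagents that add atoms: none
Why: Acidic fluoride desilylation removes both tert-butyldimethylsilyl groups without the basic conditions that would let the angeloyl group migrate or isomerise.

Step 30
Reactants: 38 diol
Product: 39 target
Conditions: Ac2O (1.1 equiv), pyridine, CH2Cl2, 0 °C
Reagents that add atoms: acetic anhydride CC(=O)OC(C)=O
Why: Selective acetylation; the primary hydroxyl reacts far faster than the secondary C3 hydroxyl next to the quaternary bridgehead C2.

Compound list

1 | 2-methylcyclopent-2-en-1-one | CC1=CCCC1=O | starting material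
2 | chloromagnesium enolate of (3R)-3-{[dimethyl(propan-2-yloxy)silyl]methyl}-2-methylcyclopentanone | CC1=C(O[Mg]Cl)CC[C@H]1C[Si](C)(C)OC(C)C | intermediate
3 | (2S,3R)-2-allyl-3-{[dimethyl(propan-2-yloxy)silyl]methyl}-2-methylcyclopentan-1-one | C=CC[C@]1(C)C(=O)CC[C@H]1C[Si](C)(C)OC(C)C | intermediate
4 | (2S,3R)-2-allyl-3-(hydroxymethyl)-2-methylcyclopentan-1-one | C=CC[C@]1(C)C(=O)CC[C@H]1CO | intermediate
5 | (2S,3R)-2-allyl-2-methyl-3-[(triethylsilyloxy)methyl]cyclopentan-1-one | C=CC[C@]1(C)C(=O)CC[C@H]1CO[Si](CC)(CC)CC | intermediate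
6 | (2S,3R)-2-methyl-2-[(E)-prop-1-enyl]-3-[(triethylsilyloxy)methyl]cyclopentan-1-one | C/C=C/[C@]1(C)C(=O)CC[C@H]1CO[Si](CC)(CC)CC | intermediate
7 | (4R,5S)-5-methyl-5-[(E)-prop-1-enyl]-4-[(triethylsilyloxy)methyl]cyclopent-2-en-1-one | C/C=C/[C@]1(C)C(=O)C=C[C@H]1CO[Si](CC)(CC)CC | intermediate
8 | tert-butyl[(1-methoxyprop-1-en-1-yl)oxy]dimethylsilane (E/Z mixture) | CC=C(OC)O[Si](C)(C)C(C)(C)C | starting material
9 | methyl 2-{3-(tert-butyldimethylsilyloxy)-4-methyl-4-[(E)-prop-1-enyl]-5-[(triethylsilyloxy)methyl]cyclopent-2-en-1-yl}propanoate (side chain trans to the C1 substituent; C6 epimers) | C/C=C/[C@]1(C)C(O[Si](C)(C)C(C)(C)C)=C[C@@H]([C@H]1CO[Si](CC)(CC)CC)C(C)C(=O)OC | intermediate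
10 | N-methoxy-N-methylamide corresponding to ester 9 | C/C=C/[C@]1(C)C(O[Si](C)(C)C(C)(C)C)=C[C@@H]([C@H]1CO[Si](CC)(CC)CC)C(C)C(=O)N(C)OC | intermediate
11 | 4-{3-(tert-butyldimethylsilyloxy)-4-methyl-4-[(E)-prop-1-enyl]-5-[(triethylsilyloxy)methyl]cyclopent-2-en-1-yl}pent-1-en-3-one (C6 epimers) | C/C=C/[C@]1(C)C(O[Si](C)(C)C(C)(C)C)=C[C@@H]([C@H]1CO[Si](CC)(CC)CC)C(C)C(=O)C=C | intermediate
12 | bicyclo[4.2.1]nonadienone: C5 ketone, C3=C4, C8=C9 enol ether with C9–OSiMe2t-Bu, C1–CH2OSiEt3, C2–CH3, C6–H/CH3 (epimers) | O=C1C=C[C@]2(C)C(O[Si](C)(C)C(C)(C)C)=C[C@@H]([C@H]2CO[Si](CC)(CC)CC)C1C | intermediate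
13 | as 12 with quaternary C6: CH2OH syn to C1, CH3 anti to C1 | O=C1C=C[C@]2(C)C(O[Si](C)(C)C(C)(C)C)=C[C@@H]([C@H]2CO[Si](CC)(CC)CC)[C@@]1(C)CO | intermediate
14 | C6–CH2OSiMe2t-Bu ether of 13 | O=C1C=C[C@]2(C)C(O[Si](C)(C)C(C)(C)C)=C[C@@H]([C@H]2CO[Si](CC)(CC)CC)[C@@]1(C)CO[Si](C)(C)C(C)(C)C | intermediate
15 | C3 pinacol boronate (boron syn to C1), C5 ketone | O=C1C[C@@H](B3OC(C)(C)C(C)(C)O3)[C@]2(C)C(O[Si](C)(C)C(C)(C)C)=C[C@@H]([C@H]2CO[Si](CC)(CC)CC)[C@@]1(C)CO[Si](C)(C)C(C)(C)C | intermediate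
16 | C3 alcohol (OH syn to C1), C5 ketone | O=C1C[C@@H](O)[C@]2(C)C(O[Si](C)(C)C(C)(C)C)=C[C@@H]([C@H]2CO[Si](CC)(CC)CC)[C@@]1(C)CO[Si](C)(C)C(C)(C)C | intermediate
17 | C3 tert-butyldimethylsilyl ether of 16 | O=C1C[C@@H](O[Si](C)(C)C(C)(C)C)[C@]2(C)C(O[Si](C)(C)C(C)(C)C)=C[C@@H]([C@H]2CO[Si](CC)(CC)CC)[C@@]1(C)CO[Si](C)(C)C(C)(C)C | intermediate
18 | C5 alcohol (OH anti to C1 and to C3–O) | O[C@@H]1C[C@@H](O[Si](C)(C)C(C)(C)C)[C@]2(C)C(O[Si](C)(C)C(C)(C)C)=C[C@@H]([C@H]2CO[Si](CC)(CC)CC)[C@@]1(C)CO[Si](C)(C)C(C)(C)C | intermediate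
19 | C5 4-methoxybenzyl ether of 18 | COc5ccc(cc5)CO[C@@H]1C[C@@H](O[Si](C)(C)C(C)(C)C)[C@]2(C)C(O[Si](C)(C)C(C)(C)C)=C[C@@H]([C@H]2CO[Si](CC)(CC)CC)[C@@]1(C)CO[Si](C)(C)C(C)(C)C | intermediate
20 | bicyclo[4.2.1]nonanone: C9 ketone, C1–CH2OH, C3–OSiMe2t-Bu, C5–O-(4-methoxybenzyl), C6(CH3)(CH2OSiMe2t-Bu) | COc5ccc(cc5)CO[C@@H]1C[C@@H](O[Si](C)(C)C(C)(C)C)[C@]2(C)C(=O)C[C@@H]([C@H]2CO)[C@@]1(C)CO[Si](C)(C)C(C)(C)C | intermediate
21 | C8-trifluoroacetyl ketone, C11 O-trifluoroacetate | COc5ccc(cc5)CO[C@@H]1C[C@@H](O[Si](C)(C)C(C)(C)C)[C@]2(C)C(=O)C(C(=O)C(F)(F)F)[C@@H]([C@H]2COC(=O)C(F)(F)F)[C@@]1(C)CO[Si](C)(C)C(C)(C)C | intermediate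
22 | C8 diazo C9 ketone | COc5ccc(cc5)CO[C@@H]1C[C@@H](O[Si](C)(C)C(C)(C)C)[C@]2(C)C(=O)C(=[N+]=[N-])[C@@H]([C@H]2CO)[C@@]1(C)CO[Si](C)(C)C(C)(C)C | intermediate
23 | bicyclo[4.1.1]octane C8 ketene | COc5ccc(cc5)CO[C@@H]1C[C@@H](O[Si](C)(C)C(C)(C)C)[C@]2(C)C(=C=O)[C@@H]([C@H]2CO)[C@@]1(C)CO[Si](C)(C)C(C)(C)C | intermediate
24 | bicyclo[4.1.1]octane C8 methyl ester (C8 epimers), C1–CH2OH | COc5ccc(cc5)CO[C@@H]1C[C@@H](O[Si](C)(C)C(C)(C)C)[C@]2(C)C(C(=O)OC)[C@@H]([C@H]2CO)[C@@]1(C)CO[Si](C)(C)C(C)(C)C | intermediate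
25 | lactone bridging C8 and C1 through C9(=O)–O–C11H2 | COc5ccc(cc5)CO[C@@H]1C[C@@H](O[Si](C)(C)C(C)(C)C)[C@]2(C)[C@@H]3[C@@H]([C@H]2COC3=O)[C@@]1(C)CO[Si](C)(C)C(C)(C)C | intermediate
26 | cyclic methyl hemiketal of the C8 acetyl / C11 alcohol (anomers) | COc5ccc(cc5)CO[C@@H]1C[C@@H](O[Si](C)(C)C(C)(C)C)[C@]2(C)[C@@H]3[C@@H]([C@H]2COC3(C)O)[C@@]1(C)CO[Si](C)(C)C(C)(C)C | intermediate
27 | C8 isopropenyl, C1–CH2OH bicyclo[4.1.1]octane | COc5ccc(cc5)CO[C@@H]1C[C@@H](O[Si](C)(C)C(C)(C)C)[C@]2(C)[C@@H](C(C)=C)[C@@H]([C@H]2CO)[C@@]1(C)CO[Si](C)(C)C(C)(C)C | intermediate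
28 | C1 aldehyde, C8 isopropenyl bicyclo[4.1.1]octane (key-step precursor) | COc5ccc(cc5)CO[C@@H]1C[C@@H](O[Si](C)(C)C(C)(C)C)[C@]2(C)[C@@H](C(C)=C)[C@@H]([C@H]2C=O)[C@@]1(C)CO[Si](C)(C)C(C)(C)C | intermediate
29 | tricyclic C11 alcohol (OH syn to C7) with C9 exocyclic methylene (key-step product) | COc5ccc(cc5)CO[C@@H]1C[C@@H](O[Si](C)(C)C(C)(C)C)[C@]2(C)[C@@H]3[C@@H]([C@H]2[C@@H](O)CC3=C)[C@@]1(C)CO[Si](C)(C)C(C)(C)C | intermediate
30 | C11 ketone with C9 exocyclic methylene | COc5ccc(cc5)CO[C@@H]1C[C@@H](O[Si](C)(C)C(C)(C)C)[C@]2(C)[C@@H]3[C@@H]([C@H]2C(=O)CC3=C)[C@@]1(C)CO[Si](C)(C)C(C)(C)C | intermediate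
31 | C11 alcohol (OH syn to C2) with C9 exocyclic methylene | COc5ccc(cc5)CO[C@@H]1C[C@@H](O[Si](C)(C)C(C)(C)C)[C@]2(C)[C@@H]3[C@@H]([C@H]2[C@H](O)CC3=C)[C@@]1(C)CO[Si](C)(C)C(C)(C)C | intermediate
32 | C9 methyl (syn to C7), C11 alcohol (syn to C2) | COc5ccc(cc5)CO[C@@H]1C[C@@H](O[Si](C)(C)C(C)(C)C)[C@]2(C)[C@@H]3[C@@H]([C@H]2[C@H](O)C[C@H]3C)[C@@]1(C)CO[Si](C)(C)C(C)(C)C | intermediate
33 | C11 ketone, C9 methyl, fully protected | COc5ccc(cc5)CO[C@@H]1C[C@@H](O[Si](C)(C)C(C)(C)C)[C@]2(C)[C@@H]3[C@@H]([C@H]2C(=O)C[C@H]3C)[C@@]1(C)CO[Si](C)(C)C(C)(C)C | intermediate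
34 | C5 alcohol | O[C@@H]1C[C@@H](O[Si](C)(C)C(C)(C)C)[C@]2(C)[C@@H]3[C@@H]([C@H]2C(=O)C[C@H]3C)[C@@]1(C)CO[Si](C)(C)C(C)(C)C | intermediate
35 | angelic acid, (Z)-2-methylbut-2-enoic acid | C/C=C(/C)C(=O)O | starting material
36 | angelic 2,4,6-trichlorobenzoic anhydride | C/C=C(/C)C(=O)OC(=O)c1c(Cl)cc(Cl)cc1Cl | intermediate
37 | C5 angelate, C3 and primary tert-butyldimethylsilyl ethers | C/C=C(/C)C(=O)O[C@@H]1C[C@@H](O[Si](C)(C)C(C)(C)C)[C@]2(C)[C@@H]3[C@@H]([C@H]2C(=O)C[C@H]3C)[C@@]1(C)CO[Si](C)(C)C(C)(C)C | intermediate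
38 | C5 angelate diol (C3–OH, primary OH) | C/C=C(/C)C(=O)O[C@@H]1C[C@@H](O)[C@]2(C)[C@@H]3[C@@H]([C@H]2C(=O)C[C@H]3C)[C@@]1(C)CO | intermediate
39 | CNP0212099.1 | C/C=C(/C)C(=O)O[C@@H]1C[C@@H](O)[C@]2(C)[C@@H]3[C@@H]([C@H]2C(=O)C[C@H]3C)[C@@]1(C)COC(C)=O | target

Total step count: 30. Longest linear sequence: 30 steps (1 → 39); angelic acid 35 and ketene acetal 8 enter as single reagents.

Steps most likely to fail

Step 22. The aluminium-bound cation may be captured by chloride or lose a ring proton instead of the methyl proton, or the Lewis acid may be held by the ether oxygens so that the closure stalls. The fallback keeps the C10–C11 bond but replaces the ene by an allylsilane addition and sets out from lactone 25. Me3SiCH2MgCl with CeCl3 (THF, −78 °C → rt) adds twice to the lactone carbonyl and gives the bis(trimethylsilylmethyl) carbinol F1. Peterson elimination on silica gel then gives the allylsilane alcohol F2, and Dess–Martin oxidation the allylsilane aldehyde F3. BF3·OEt2 (CH2Cl2, −78 °C) closes the ring by intramolecular Hosomi–Sakurai allylation, in which the β-silyl cation can only collapse to the exocyclic methylene. This comes back to the route at 29; any C11 epimer formed is compound 31, and both are carried on through steps 23 and 24.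

Step 25. The catalyst may fail to bind on the face shielded by the C2 methyl group, so that hydrogen adds undirected from the open face and C9 is formed with the wrong configuration. The fallback sets out from 29 and places the C9 methyl group by conjugate addition from the open face instead. Ozonolysis (O3, CH2Cl2/MeOH, −78 °C, then Me2S) gives the C9 ketone C11 alcohol F4, and TsNHNH2 the tosylhydrazone F5. A Shapiro reaction (n-BuLi, THF, −78 → 0 °C; deprotonation at C10) gives the C9=C10 allylic alcohol F6, and Dess–Martin oxidation the enone F7. Me2CuLi (Et2O, −78 °C) then adds to C9 from the C7–H side, anti to the methyl-bearing C2 bridge, and the sequence comes back to the route at 33.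

Step 9. Formaldehyde may enter on the ring face syn to the two-carbon bridge, which gives the C6 epimer. The fallback reverses the order in which the two C6 substituents are introduced and sets out from enone 7. Mukaiyama–Michael addition of the silyl ketene acetal F8 of methyl 3-(tert-butyldimethylsilyloxy)propanoate gives adduct F9. The one-flask Weinreb sequence of step 7 gives vinyl ketone F10, and ring-closing metathesis as in step 8 gives the bicyclic enone F11, which carries H and CH2OSiMe2t-Bu on C6. Deprotonation with LiN(i-Pr)2 and methylation with MeI (THF, −78 °C) then bring in the methyl group on the face that formaldehyde had preferred, and the sequence comes back to the route at 14.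

Further compounds

F1 | step 22 | bis(trimethylsilylmethyl) carbinol on C8 with C1–CH2OH | COc5ccc(cc5)CO[C@@H]1C[C@@H](O[Si](C)(C)C(C)(C)C)[C@]2(C)[C@@H](C(O)(C[Si](C)(C)C)C[Si](C)(C)C)[C@@H]([C@H]2CO)[C@@]1(C)CO[Si](C)(C)C(C)(C)C
F2 | step 22 | allylsilane alcohol: C8–C(=CH2)CH2SiMe3 with C1–CH2OH | COc5ccc(cc5)CO[C@@H]1C[C@@H](O[Si](C)(C)C(C)(C)C)[C@]2(C)[C@@H](C(=C)C[Si](C)(C)C)[C@@H]([C@H]2CO)[C@@]1(C)CO[Si](C)(C)C(C)(C)C
F3 | step 22 | allylsilane aldehyde: C8–C(=CH2)CH2SiMe3 with C1–CHO | COc5ccc(cc5)CO[C@@H]1C[C@@H](O[Si](C)(C)C(C)(C)C)[C@]2(C)[C@@H](C(=C)C[Si](C)(C)C)[C@@H]([C@H]2C=O)[C@@]1(C)CO[Si](C)(C)C(C)(C)C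
F4 | step 25 | tricyclic C9 ketone C11 alcohol | COc5ccc(cc5)CO[C@@H]1C[C@@H](O[Si](C)(C)C(C)(C)C)[C@]2(C)[C@@H]3[C@@H]([C@H]2[C@@H](O)CC3=O)[C@@]1(C)CO[Si](C)(C)C(C)(C)C
F5 | step 25 | C9 tosylhydrazone of F4 | COc5ccc(cc5)CO[C@@H]1C[C@@H](O[Si](C)(C)C(C)(C)C)[C@]2(C)[C@@H]3[C@@H]([C@H]2[C@@H](O)CC3=NNS(=O)(=O)c4ccc(C)cc4)[C@@]1(C)CO[Si](C)(C)C(C)(C)C
F6 | step 25 | C9=C10 allylic C11 alcohol | COc5ccc(cc5)CO[C@@H]1C[C@@H](O[Si](C)(C)C(C)(C)C)[C@]2(C)[C@@H]3[C@@H]([C@H]2[C@@H](O)C=C3)[C@@]1(C)CO[Si](C)(C)C(C)(C)C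
F7 | step 25 | C9=C10 C11 enone | COc5ccc(cc5)CO[C@@H]1C[C@@H](O[Si](C)(C)C(C)(C)C)[C@]2(C)[C@@H]3[C@@H]([C@H]2C(=O)C=C3)[C@@]1(C)CO[Si](C)(C)C(C)(C)C
F8 | step 9 | tert-butyl{[3-(tert-butyldimethylsilyloxy)-1-methoxyprop-1-en-1-yl]oxy}dimethylsilane | COC(=CCO[Si](C)(C)C(C)(C)C)O[Si](C)(C)C(C)(C)C
F9 | step 9 | methyl 3-(tert-butyldimethylsilyloxy)-2-{cyclopentenyl}propanoate, ring as in 9 | C/C=C/[C@]1(C)C(O[Si](C)(C)C(C)(C)C)=C[C@@H]([C@H]1CO[Si](CC)(CC)CC)C(CO[Si](C)(C)C(C)(C)C)C(=O)OC
F10 | step 9 | vinyl ketone from F9 | C/C=C/[C@]1(C)C(O[Si](C)(C)C(C)(C)C)=C[C@@H]([C@H]1CO[Si](CC)(CC)CC)C(CO[Si](C)(C)C(C)(C)C)C(=O)C=C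
F11 | step 9 | bicyclo[4.2.1]nonadienone with C6–H and C6–CH2OSiMe2t-Bu | O=C1C=C[C@]2(C)C(O[Si](C)(C)C(C)(C)C)=C[C@@H]([C@H]2CO[Si](CC)(CC)CC)C1CO[Si](C)(C)C(C)(C)C
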